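**Retrosynthetic overview** (ring atoms: C1 ketone carbon, C2 methyl-bearing oxirane carbon, C3 oxirane CH, C4 CH2, C5 carbon with the side chain, C6 carbon with the senecioate)

1. Endgame: the C1 ketone comes from an alcohol, the oxirane from hydroxyl-directed epoxidation of that allylic alcohol (alkaline peroxide on the enone is expected to enter anti to the C5 chain, the wrong face), and the C6 ester from α′-hydroxylation and acylation of a 2-methylcyclohex-2-enone.
2. Key disconnection: C1–C2 and C3–C4 are cut together; C2–C3 with its methyl becomes a silyl-capped propyne, and C4–C5–C6–C1 becomes a 3-substituted cyclobutanone. Forward, nickel-catalysed alkyne insertion into one C(acyl)–CH2 bond expands the four-membered ring to the six-membered enone and creates the C5 stereocentre.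
3. Enabling feature: C2/C3 form a two-carbon unit that sits at the alkyne oxidation level once drawn as the enone, flanked by the carbonyl C1 and the unsubstituted methylene C4. C5 lies opposite, on the mirror plane of the cyclobutanone ring C1/C6/C5/C4, so ring strain drives the insertion and no ring stereocentre is needed beforehand.
4. Side chain: the C(=CH2)–CH(O) bond is made before the key step by asymmetric Nozaki–Hiyama–Kishi coupling of a cyclobutyl enol triflate with 4-methylpent-3-enal.
5. Ring order: cyclobutane (bought in), then the six-membered ring (step 8), then the oxirane (step 14).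

Key step: step 8

Remark on the chemistry: for the chiral ligands of steps 4 and 8 the antipode is chosen that gives the configuration drawn; a test run decides which one is taken.

**Route**

Step 1
Reactants: 1 3,3-dimethoxycyclobutane-1-carboxylic acid
Product: 3 1-(3,3-dimethoxycyclobutyl)ethan-1-one, via dilithium gem-diolate 2 (not isolated)
Conditions: MeLi (2.2 equiv), Et2O, −78 °C to 0 °C; then H2O
Reagents that add atoms: methyllithium, [Li]C
Why: The first equivalent of methyllithium deprotonates the acid and the second adds to the carboxylate to give the gem-diolate, which is stable until the aqueous quench and therefore stops at the methyl ketone (organolithium addition to a carboxylate), while the dimethyl ketal is inert to the base.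

Step 2
Reactants: 3 1-(3,3-dimethoxycyclobutyl)ethan-1-one
Product: 5 1-(3,3-dimethoxycyclobutyl)ethenyl trifluoromethanesulfonate, via potassium enolate 4 (not isolated)
Conditions: KHMDS, THF, −78 °C; then PhNTf2, −78 °C to 0 °C
Reagents that add atoms: N-phenylbis(trifluoromethanesulfonimide), O=S(=O)(N(c1ccccc1)S(=O)(=O)C(F)(F)F)C(F)(F)F
Why: Kinetic deprotonation with KHMDS at −78 °C occurs at the methyl group and not at the cyclobutyl methine (an enolate double bond exocyclic to the four-membered ring is strained), and O-sulfonylation of the enolate with PhNTf2 gives the 1,1-disubstituted enol triflate (enol triflate formation).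

Step 3
Reactants: 6 4-methylpent-3-en-1-ol
Product: 7 4-methylpent-3-enal
Conditions: Dess–Martin periodinane, pyridine, CH2Cl2, 0 °C; used at once as a solution
Reagents that add atoms: none
Why: Dess–Martin oxidation in the presence of pyridine is fast and non-acidic, so the primary alcohol is taken to the β,γ-unsaturated aldehyde without migration of the double bond into conjugation, and the aldehyde is carried on at once.

Step 4
Reactants: 5 1-(3,3-dimethoxycyclobutyl)ethenyl trifluoromethanesulfonate, 7 4-methylpent-3-enal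
Product: 8 (3R)-2-(3,3-dimethoxycyclobutyl)-6-methylhepta-1,5-dien-3-ol
Conditions: CrCl2 (10 mol%), chiral 2-(2-sulfonamidophenyl)oxazoline ligand (11 mol%), proton sponge (11 mol%), NiCl2(2,9-dimethyl-1,10-phenanthroline) (2 mol%), Mn (2 equiv), ZrCp2Cl2 (1.1 equiv), LiCl (2 equiv), MeCN, rt; aqueous work-up
Reagents that add atoms: none
Why: In the catalytic asymmetric Nozaki–Hiyama–Kishi coupling nickel (reduced in the flask to the zerovalent state) inserts into the C–OTf bond, transmetalation gives an alkenyl species of trivalent chromium bound to the chiral sulfonamide ligand, and this adds to the aldehyde face selected by the ligand to set the (R)-carbinol, while ketal and trisubstituted alkene are inert to the non-basic organochromium reagent.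

Step 5
Reactants: 8 (3R)-2-(3,3-dimethoxycyclobutyl)-6-methylhepta-1,5-dien-3-ol
Product: 9 tert-butyl{[(3R)-2-(3,3-dimethoxycyclobutyl)-6-methylhepta-1,5-dien-3-yl]oxy}dimethylsilane
Conditions: TBSCl, imidazole, DMF, 40 °C
Reagents that add atoms: tert-butyldimethylsilyl chloride, CC(C)(C)[Si](C)(C)Cl
Why: Standard silylation of a secondary alcohol with TBSCl and imidazole, chosen because a silyl ether, unlike the final allylic acetate, does not ionize on zerovalent nickel in step 8.

Step 6
Reactants: 9 tert-butyl{[(3R)-2-(3,3-dimethoxycyclobutyl)-6-methylhepta-1,5-dien-3-yl]oxy}dimethylsilane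
Product: 10 3-[(3R)-3-{[tert-butyl(dimethyl)silyl]oxy}-6-methylhepta-1,5-dien-2-yl]cyclobutan-1-one
Conditions: p-TsOH·H2O (10 mol%), acetone–H2O (10:1), rt
Reagents that add atoms: water, O
Why: Acid-catalysed transketalization to acetone unmasks the cyclobutanone under conditions mild enough for the hindered secondary TBS ether and the two alkenes (ketal hydrolysis).

Step 7
Reactants: 11 prop-1-yn-1-ylmagnesium bromide, 12 benzylchlorodimethylsilane
Product: 13 benzyldimethyl(prop-1-yn-1-yl)silane
Conditions: THF, 0 °C to rt
Reagents that add atoms: none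
Why: Nucleophilic substitution at silicon by the alkynyl Grignard reagent gives the silylalkyne, and the benzyldimethylsilyl group is chosen because fluoride later removes it from an alkene carbon under mild conditions.

Step 8
Reactants: 10 3-[(3R)-3-{[tert-butyl(dimethyl)silyl]oxy}-6-methylhepta-1,5-dien-2-yl]cyclobutan-1-one, 13 benzyldimethyl(prop-1-yn-1-yl)silane
Product: 14 (5S)-3-[benzyl(dimethyl)silyl]-5-[(3R)-3-{[tert-butyl(dimethyl)silyl]oxy}-6-methylhepta-1,5-dien-2-yl]-2-methylcyclohex-2-en-1-one
Conditions: Ni(cod)2 (10 mol%), BINOL N,N-bis(1-phenylethyl)phosphoramidite (20 mol%; the diastereomer with the axis unlike both benzylic centres, whichever enantiomer leads to 14), 13 (2 equiv), toluene, 80 °C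
Reagents that add atoms: none
Why: Proposed new method: zerovalent nickel joins the strained C=O of 10 and alkyne 13 by oxidative cyclization to an oxanickelacyclopentene, β-carbon elimination then cleaves one C(acyl)–CH2 bond of the four-membered ring, and C(sp2)–C(sp3) reductive elimination from the resulting seven-membered nickelacycle gives the enone, so that C1–C2 and C3–C4 are made in one catalytic cycle. The closest known reaction type is the nickel-catalysed intermolecular insertion of internal alkynes into 3-substituted cyclobutanones with achiral trialkylphosphines, and enantioselective nickel/phosphoramidite insertions are known for tethered alkenes; new here is the ligand-controlled choice between the two diastereotopic acyl–CH2 bonds in the intermolecular alkyne case. The six-membered ring is closed by two-carbon ring expansion of the cyclobutanone (formal [4+2]), the ring-closing event being the reductive elimination. The only new stereocentre, C5, is set when the ligand-bound nickel alkoxide selects one of the two CH2 arms in the β-carbon elimination, so it is under catalyst control and not under control of the distant silyl ether carbon. The step needs alkyne regioselectivity, which the silyl group secures because the silicon-bearing carbon binds nickel and the methyl-bearing carbon bonds to C1 (silicon also stands in for the C3 hydrogen, which a terminal alkyne could not deliver with this orientation), and it needs chemoselectivity, which is secured by the inertness of the unactivated alkenes and by a silyl ether in place of an ionizable allylic ester. Release of ring strain drives the sequence, and reductive elimination is expected to outrun β-hydride loss from C5 as in the known 3-monosubstituted cases.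

Step 9
Reactants: 14 (5S)-3-[benzyl(dimethyl)silyl]-5-[(3R)-3-{[tert-butyl(dimethyl)silyl]oxy}-6-methylhepta-1,5-dien-2-yl]-2-methylcyclohex-2-en-1-one
Product: 15 (5R)-5-[(3R)-3-hydroxy-6-methylhepta-1,5-dien-2-yl]-2-methylcyclohex-2-en-1-one
Conditions: TBAF (3.5 equiv), THF, 0 °C to rt
Reagents that add atoms: none
Why: Fluoride-promoted protodesilylation of an alkenyl benzyldimethylsilane (fluoride attack at silicon, loss of the benzyl group as toluene and protonolysis of the activated C–Si bond with the double bond staying in place) is favoured here because the carbon that leaves silicon is the β-carbon of an enone, and the same reagent cleaves the TBS ether, with no stereocentre touched.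

Step 10
Reactants: 15 (5R)-5-[(3R)-3-hydroxy-6-methylhepta-1,5-dien-2-yl]-2-methylcyclohex-2-en-1-one
Product: 16 (5R)-5-[(3R)-3-acetoxy-6-methylhepta-1,5-dien-2-yl]-2-methylcyclohex-2-en-1-one
Conditions: Ac2O, pyridine, DMAP (cat.), CH2Cl2, rt
Reagents that add atoms: acetic anhydride, CC(=O)OC(C)=O
Why: DMAP-catalysed acetylation of the secondary allylic alcohol puts the final acetate in place before the ring carries any hydroxyl, so the two ester positions never have to be distinguished.

Step 11
Reactants: 16 (5R)-5-[(3R)-3-acetoxy-6-methylhepta-1,5-dien-2-yl]-2-methylcyclohex-2-en-1-one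
Product: 18 (5S,6S)-5-[(3R)-3-acetoxy-6-methylhepta-1,5-dien-2-yl]-6-hydroxy-2-methylcyclohex-2-en-1-one, via sodium dienolate 17 (not isolated)
Conditions: NaHMDS (1.1 equiv), THF, −78 °C; then 3-phenyl-2-(phenylsulfonyl)oxaziridine, −78 °C; sat. aq. NH4Cl
Reagents that add atoms: 3-phenyl-2-(phenylsulfonyl)oxaziridine, O=S(=O)(N1OC1c1ccccc1)c1ccccc1
Why: NaHMDS at −78 °C removes the C6 proton of the enone kinetically (cross-conjugated enolate, faster than deprotonation of the acetate or of C4), and the N-sulfonyloxaziridine transfers oxygen to the enolate face anti to the adjacent C5 side chain, which sets the 6-hydroxyl trans to it (enolate hydroxylation).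

Step 12
Reactants: 18 (5S,6S)-5-[(3R)-3-acetoxy-6-methylhepta-1,5-dien-2-yl]-6-hydroxy-2-methylcyclohex-2-en-1-one
Product: 19 (5S,6S)-5-[(3R)-3-acetoxy-6-methylhepta-1,5-dien-2-yl]-2-methyl-6-[(3-methylbut-2-enoyl)oxy]cyclohex-2-en-1-one
Conditions: 3-methylbut-2-enoyl chloride, pyridine, DMAP (cat.), CH2Cl2, 0 °C
Reagents that add atoms: 3-methylbut-2-enoyl chloride, CC(C)=CC(=O)Cl
Why: DMAP-catalysed acylation of the α-hydroxy ketone with the acid chloride in pyridine, a base too weak to epimerize C6 or to move the double bond of the senecioate out of conjugation.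

Step 13
Reactants: 19 (5S,6S)-5-[(3R)-3-acetoxy-6-methylhepta-1,5-dien-2-yl]-2-methyl-6-[(3-methylbut-2-enoyl)oxy]cyclohex-2-en-1-one
Product: 20 (1S,5S,6S)-5-[(3R)-3-acetoxy-6-methylhepta-1,5-dien-2-yl]-2-methyl-6-[(3-methylbut-2-enoyl)oxy]cyclohex-2-en-1-ol
Conditions: NaBH4, CeCl3·7H2O, MeOH, −78 °C
Reagents that add atoms: none
Why: Luche reduction gives 1,2-reduction only, and axial delivery of hydride to the half-chair in which the C5 and C6 substituents are both pseudo-equatorial sets the new carbinol pseudo-equatorial, trans to the C6 ester and cis to the C5 side chain, as in the reduction of carvone to cis-carveol.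

Step 14
Reactants: 20 (1S,5S,6S)-5-[(3R)-3-acetoxy-6-methylhepta-1,5-dien-2-yl]-2-methyl-6-[(3-methylbut-2-enoyl)oxy]cyclohex-2-en-1-ol
Product: 21 (1R,2R,3S,5S,6S)-5-[(3R)-3-acetoxy-6-methylhepta-1,5-dien-2-yl]-2,3-epoxy-2-methyl-6-[(3-methylbut-2-enoyl)oxy]cyclohexan-1-ol
Conditions: VO(acac)2 (5 mol%), t-BuOOH (decane solution, 1.5 equiv), CH2Cl2, 0 °C to rt
Reagents that add atoms: tert-butyl hydroperoxide, CC(C)(C)OO
Why: Vanadium-catalysed hydroxyl-directed epoxidation transfers oxygen from the vanadate-bound peroxide to the ring alkene on the face of the C1 hydroxyl, which sets C2 and C3 with the oxirane cis to the C5 side chain and trans to the C6 ester, and leaves the two alkenes without a free neighbouring hydroxyl and the electron-poor enoate untouched.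

Step 15
Reactants: 21 (1R,2R,3S,5S,6S)-5-[(3R)-3-acetoxy-6-methylhepta-1,5-dien-2-yl]-2,3-epoxy-2-methyl-6-[(3-methylbut-2-enoyl)oxy]cyclohexan-1-ol
Product: 22 (2S,3S,5S,6S)-5-[(3R)-3-acetoxy-6-methylhepta-1,5-dien-2-yl]-2,3-epoxy-2-methyl-6-[(3-methylbut-2-enoyl)oxy]cyclohexan-1-one
Conditions: Dess–Martin periodinane, pyridine, CH2Cl2, 0 °C to rt
Reagents that add atoms: none
Why: Dess–Martin oxidation converts the secondary epoxy alcohol into the α,β-epoxy ketone under buffered non-basic conditions that neither epimerize C6 nor open the oxirane, which completes the target.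

**Compound list**

1 | 3,3-dimethoxycyclobutane-1-carboxylic acid | COC1(OC)CC(C(=O)O)C1 | starting material
2 | dilithium 1-(3,3-dimethoxycyclobutyl)ethane-1,1-diolate (not isolated) | [Li+].[Li+].CC([O-])([O-])C1CC(OC)(OC)C1 | intermediate
3 | 1-(3,3-dimethoxycyclobutyl)ethan-1-one | CC(=O)C1CC(OC)(OC)C1 | intermediate
4 | potassium 1-(3,3-dimethoxycyclobutyl)ethen-1-olate (not isolated) | [K+].C=C([O-])C1CC(OC)(OC)C1 | intermediate
5 | 1-(3,3-dimethoxycyclobutyl)ethenyl trifluoromethanesulfonate | C=C(OS(=O)(=O)C(F)(F)F)C1CC(OC)(OC)C1 | intermediate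
6 | 4-methylpent-3-en-1-ol | CC(C)=CCCO | starting material
7 | 4-methylpent-3-enal | CC(C)=CCC=O | intermediate
8 | (3R)-2-(3,3-dimethoxycyclobutyl)-6-methylhepta-1,5-dien-3-ol | C=C([C@@H](CC=C(C)C)O)C1CC(OC)(OC)C1 | intermediate
9 | tert-butyl{[(3R)-2-(3,3-dimethoxycyclobutyl)-6-methylhepta-1,5-dien-3-yl]oxy}dimethylsilane | C=C([C@@H](CC=C(C)C)O[Si](C)(C)C(C)(C)C)C1CC(OC)(OC)C1 | intermediate
10 | 3-[(3R)-3-{[tert-butyl(dimethyl)silyl]oxy}-6-methylhepta-1,5-dien-2-yl]cyclobutan-1-one (ring carbon 3 is not yet a stereocentre) | C=C([C@@H](CC=C(C)C)O[Si](C)(C)C(C)(C)C)C1CC(=O)C1 | intermediate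
11 | prop-1-yn-1-ylmagnesium bromide (THF solution) | CC#C[Mg]Br | starting material
12 | benzylchlorodimethylsilane | C[Si](C)(Cl)Cc1ccccc1 | starting material
13 | benzyldimethyl(prop-1-yn-1-yl)silane | CC#C[Si](C)(C)Cc1ccccc1 | intermediate
14 | (5S)-3-[benzyl(dimethyl)silyl]-5-[(3R)-3-{[tert-butyl(dimethyl)silyl]oxy}-6-methylhepta-1,5-dien-2-yl]-2-methylcyclohex-2-en-1-one | C=C([C@@H](CC=C(C)C)O[Si](C)(C)C(C)(C)C)[C@@H]1CC([Si](C)(C)Cc2ccccc2)=C(C)C(=O)C1 | intermediate
15 | (5R)-5-[(3R)-3-hydroxy-6-methylhepta-1,5-dien-2-yl]-2-methylcyclohex-2-en-1-one (same arrangement at C5 as in 14; the descriptor changes because silicon is gone) | C=C([C@@H](CC=C(C)C)O)[C@@H]1CC=C(C)C(=O)C1 | intermediate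
16 | (5R)-5-[(3R)-3-acetoxy-6-methylhepta-1,5-dien-2-yl]-2-methylcyclohex-2-en-1-one | C=C([C@@H](CC=C(C)C)OC(C)=O)[C@@H]1CC=C(C)C(=O)C1 | intermediate
17 | sodium dienolate of 16, deprotonated at C6 (not isolated) | [Na+].C=C([C@@H](CC=C(C)C)OC(C)=O)[C@@H]1CC=C(C)C([O-])=C1 | intermediate
18 | (5S,6S)-5-[(3R)-3-acetoxy-6-methylhepta-1,5-dien-2-yl]-6-hydroxy-2-methylcyclohex-2-en-1-one (6-OH trans to the C5 chain; the C5 descriptor changes because of the new oxygen) | C=C([C@@H](CC=C(C)C)OC(C)=O)[C@@H]1CC=C(C)C(=O)[C@H]1O | intermediate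
19 | (5S,6S)-5-[(3R)-3-acetoxy-6-methylhepta-1,5-dien-2-yl]-2-methyl-6-[(3-methylbut-2-enoyl)oxy]cyclohex-2-en-1-one | C=C([C@@H](CC=C(C)C)OC(C)=O)[C@@H]1CC=C(C)C(=O)[C@H]1OC(=O)C=C(C)C | intermediate
20 | (1S,5S,6S)-5-[(3R)-3-acetoxy-6-methylhepta-1,5-dien-2-yl]-2-methyl-6-[(3-methylbut-2-enoyl)oxy]cyclohex-2-en-1-ol (1-OH trans to the C6 ester, cis to the C5 chain) | C=C([C@@H](CC=C(C)C)OC(C)=O)[C@@H]1CC=C(C)[C@H](O)[C@H]1OC(=O)C=C(C)C | intermediate
21 | (1R,2R,3S,5S,6S)-5-[(3R)-3-acetoxy-6-methylhepta-1,5-dien-2-yl]-2,3-epoxy-2-methyl-6-[(3-methylbut-2-enoyl)oxy]cyclohexan-1-ol (oxirane cis to 1-OH and to the C5 chain) | C=C([C@@H](CC=C(C)C)OC(C)=O)[C@@H]1C[C@@H]2O[C@]2(C)[C@H](O)[C@H]1OC(=O)C=C(C)C | intermediate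
22 | (2S,3S,5S,6S)-5-[(3R)-3-acetoxy-6-methylhepta-1,5-dien-2-yl]-2,3-epoxy-2-methyl-6-[(3-methylbut-2-enoyl)oxy]cyclohexan-1-one, CNP0168401.1 | C=C([C@@H](CC=C(C)C)OC(C)=O)[C@@H]1C[C@@H]2O[C@]2(C)C(=O)[C@H]1OC(=O)C=C(C)C | target

**Step count**

Total: 15 steps (steps 3 and 7 make the two small coupling partners). Longest linear sequence: 13 steps (1, 2, 4, 5, 6, 8 to 15).

**Steps most likely to fail**

1. Step 8 (the labelled step). What may go wrong: poor discrimination by the chiral nickel catalyst between the two diastereotopic C(acyl)–CH2 bonds of 10, so that C5 forms unselectively, or slow turnover with the phosphoramidite. Fallback with known chemistry, setting out from 10 and returning at 18: the ring stereocentres are fixed before the ring expansion. Deprotonation of 10 with a chiral lithium amide (lithium bis(1-phenylethyl)amide of the appropriate handedness for F1, LiCl, THF, −100 °C) distinguishes the two α-methylene groups, and oxidation of the lithium enolate with 3-phenyl-2-(phenylsulfonyl)oxaziridine anti to the side chain should give trans-2-hydroxy-3-alkenylcyclobutanone F1. 4-Methoxybenzyl trichloroacetimidate with catalytic Sc(OTf)3 should give the PMB ether F2. Insertion of 13 with the achiral catalyst Ni(cod)2/PCy3 (toluene, 100 °C), in which β-carbon elimination is expected to move the unsubstituted CH2 and not the oxygen-bearing carbon to nickel, should give the 6-(PMB-oxy)-3-silyl enone F3. TBAF should then give the hydroxy enone F4, Ac2O/pyridine/DMAP the acetate F5, and DDQ (CH2Cl2, pH 7 buffer) should free the C6 hydroxyl to give 18. Steps 9 to 11 then fall away.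

2. Step 9. What may go wrong: slow C–Si cleavage at the β-carbon of the enone, with the basic fluoride meanwhile causing double-bond migration, self-condensation or conjugate addition of the freed side-chain alkoxide. Fallback, setting out from 14 and returning at 16: silicon is removed only after the enone has been reduced, from a non-conjugated alkenylsilane. HF·pyridine (THF, 0 °C) should cleave the TBS ether alone to give the silyl enone alcohol F6; Ac2O/pyridine/DMAP should give the silyl enone acetate F7; Luche reduction should give the silylated allylic alcohol F8; TBAF (THF, 0 °C) should remove the benzyldimethylsilyl group to give the allylic alcohol F9; Dess–Martin oxidation returns 16.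

3. Step 4. What may go wrong: insufficient enantioselectivity in the chromium addition, or migration of the β,γ-double bond of 7 into conjugation before it couples. Fallback, setting out from 8 of insufficient enantiomeric purity (or racemic 8 from the same coupling without the chiral ligand) and returning at 8: Dess–Martin oxidation should give the α-methylene ketone F10, and CBS reduction with the (S)-2-methyl-oxazaborolidine and catecholborane (toluene, −78 °C) should set the (R)-carbinol by reagent control.

**Further compounds**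

F1 | step 8 | trans-2-hydroxy-3-[(3R)-3-{[tert-butyl(dimethyl)silyl]oxy}-6-methylhepta-1,5-dien-2-yl]cyclobutan-1-one | C=C([C@@H](CC=C(C)C)O[Si](C)(C)C(C)(C)C)[C@@H]1CC(=O)[C@H]1O
F2 | step 8 | trans-2-[(4-methoxybenzyl)oxy]-3-[(3R)-3-{[tert-butyl(dimethyl)silyl]oxy}-6-methylhepta-1,5-dien-2-yl]cyclobutan-1-one | C=C([C@@H](CC=C(C)C)O[Si](C)(C)C(C)(C)C)[C@@H]1CC(=O)[C@H]1OCc1ccc(OC)cc1
F3 | step 8 | 5,6-trans-3-[benzyl(dimethyl)silyl]-5-[(3R)-3-{[tert-butyl(dimethyl)silyl]oxy}-6-methylhepta-1,5-dien-2-yl]-6-[(4-methoxybenzyl)oxy]-2-methylcyclohex-2-en-1-one | C=C([C@@H](CC=C(C)C)O[Si](C)(C)C(C)(C)C)[C@@H]1CC([Si](C)(C)Cc2ccccc2)=C(C)C(=O)[C@H]1OCc1ccc(OC)cc1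
F4 | step 8 | 5,6-trans-5-[(3R)-3-hydroxy-6-methylhepta-1,5-dien-2-yl]-6-[(4-methoxybenzyl)oxy]-2-methylcyclohex-2-en-1-one | C=C([C@@H](CC=C(C)C)O)[C@@H]1CC=C(C)C(=O)[C@H]1OCc1ccc(OC)cc1
F5 | step 8 | 5,6-trans-5-[(3R)-3-acetoxy-6-methylhepta-1,5-dien-2-yl]-6-[(4-methoxybenzyl)oxy]-2-methylcyclohex-2-en-1-one | C=C([C@@H](CC=C(C)C)OC(C)=O)[C@@H]1CC=C(C)C(=O)[C@H]1OCc1ccc(OC)cc1
F6 | step 9 | (5S)-3-[benzyl(dimethyl)silyl]-5-[(3R)-3-hydroxy-6-methylhepta-1,5-dien-2-yl]-2-methylcyclohex-2-en-1-one | C=C([C@@H](CC=C(C)C)O)[C@@H]1CC([Si](C)(C)Cc2ccccc2)=C(C)C(=O)C1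
F7 | step 9 | (5S)-5-[(3R)-3-acetoxy-6-methylhepta-1,5-dien-2-yl]-3-[benzyl(dimethyl)silyl]-2-methylcyclohex-2-en-1-one | C=C([C@@H](CC=C(C)C)OC(C)=O)[C@@H]1CC([Si](C)(C)Cc2ccccc2)=C(C)C(=O)C1
F8 | step 9 | 1,5-cis-5-[(3R)-3-acetoxy-6-methylhepta-1,5-dien-2-yl]-3-[benzyl(dimethyl)silyl]-2-methylcyclohex-2-en-1-ol | C=C([C@@H](CC=C(C)C)OC(C)=O)[C@@H]1CC([Si](C)(C)Cc2ccccc2)=C(C)[C@H](O)C1
F9 | step 9 | 1,5-cis-5-[(3R)-3-acetoxy-6-methylhepta-1,5-dien-2-yl]-2-methylcyclohex-2-en-1-ol | C=C([C@@H](CC=C(C)C)OC(C)=O)[C@@H]1CC=C(C)[C@H](O)C1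
F10 | step 4 | 2-(3,3-dimethoxycyclobutyl)-6-methylhepta-1,5-dien-3-one | C=C(C(=O)CC=C(C)C)C1CC(OC)(OC)C1
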